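## Retrosynthetic overview

1. The dihydropyran ring of myrtucommulone K is cut at C5–C1′ and C4–O (inverse-electron-demand oxa-Diels–Alder), giving isobutylidenesyncarpic acid and (−)-β-caryophyllene.
2. (−)-β-Caryophyllene delivers the cyclobutane, the nine-membered ring, the exocyclic methylene and the C1/C9 stereocentres intact.
3. Isobutylidenesyncarpic acid comes from syncarpic acid and isobutyraldehyde (Knoevenagel condensation through a Mannich base).
4. Syncarpic acid comes from 2,4,6-trihydroxyacetophenone by dearomative C-tetramethylation and deacetylation.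
5. Ring order: trione ring first (from the arene), pyran ring last; the two carbocycles of the terpene are never built.

Assumption: the phosphoric acid enantiomer of step 4 can be chosen so that its pocket leaves the Si face of C1′ of compound 6 open; this induction is a working hypothesis for a new substrate class and has not been tested.

Numbering used for compound 8: terpene carbons keep caryophyllene numbering (C1 and C9 are the cyclobutane methines, C4 the O-bearing quaternary carbon with the methyl group, C5 the adjacent ring-fusion CH, C8 the carbon carrying the exocyclic methylene); C1′ is the isopropyl-bearing CH.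

## Route

Step 1
Reactants: 1 2,4,6-trihydroxyacetophenone [1-(2,4,6-trihydroxyphenyl)ethanone]
Product: 2 acetylsyncarpic acid [2-acetyl-3-hydroxy-4,4,6,6-tetramethylcyclohex-2-ene-1,5-dione; enol form of the 2-acetyl trione; achiral]
Conditions: MeI (6 equiv), NaOMe (5 equiv), MeOH, 0 °C to reflux, 6 h; then 1 M aq. HCl
Reagents that add atoms: iodomethane (MeI), CI
Why: Exhaustive C-alkylation of the phloroglucinol polyanion (dearomative gem-dimethylation) works because the acetyl group blocks one ring carbon, so each of the two free ring carbons takes two methyl groups and the enolised β-triketone results; no stereocentre is formed.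

Step 2
Reactants: 2 acetylsyncarpic acid
Product: 3 syncarpic acid [5-hydroxy-2,2,6,6-tetramethylcyclohex-4-ene-1,3-dione; enol form of 2,2,4,4-tetramethylcyclohexane-1,3,5-trione; achiral]
Conditions: 6 M aq. HCl, reflux, 16 h
Reagents that add atoms: none
Why: Acid-mediated retro-Claisen deacylation of a 2-acyl-1,3-dione, in which water adds to the exocyclic ketone and C–C cleavage releases acetic acid and the stabilised enol of syncarpic acid; no stereocentre is formed.

Step 3
Reactants: 3 syncarpic acid; 4 isobutyraldehyde (2-methylpropanal)
Product: 6 isobutylidenesyncarpic acid [2,2,4,4-tetramethyl-6-(2-methylpropylidene)cyclohexane-1,3,5-trione; achiral], via piperidine Mannich base 5 (not isolated)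
Conditions: piperidine (1.1 equiv), CH2Cl2, rt, 1 h; then 1 M aq. HCl, 0 °C; used at once
Reagents that add atoms: none
Why: Knoevenagel condensation run as a Mannich reaction/elimination, in which the iminium ion from piperidine and the aldehyde is trapped by the enol of 3 to give the racemic Mannich base 5 (which cannot undergo a second Michael addition of 3) and N-protonation then triggers β-elimination of piperidine to the alkylidene 6, which has no stereocentre and no E/Z issue because the trione is symmetric.

Step 4
Reactants: 6 isobutylidenesyncarpic acid; 7 (−)-β-caryophyllene [(1R,4E,9S)-4,11,11-trimethyl-8-methylidenebicyclo[7.2.0]undec-4-ene]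
Product: 8 myrtucommulone K [(1R,4R,5S,9S,1′R); dihydropyran fused to the trione at the enol ether and to the nine-membered ring at C4–C5; C4-methyl and H-5 trans; isopropyl on the same face as the C4-methyl; H-5 and H-1′ cis; exocyclic methylene and cyclobutane unchanged]
Conditions: 3,3′-bis(2,4,6-triisopropylphenyl)-1,1′-binaphthyl-2,2′-diyl hydrogen phosphate (10 mol%, using the enantiomer that gives (1′R)-8), 7 (1.5 equiv), 4 Å MS, toluene, −40 °C, 48 h
Reagents that add atoms: none
Why: Proposed new method: a catalyst-controlled inverse-electron-demand oxa-Diels–Alder reaction in which the chiral phosphoric acid hydrogen-bonds to (partly protonates) a ring carbonyl of 6 next to the alkylidene, lowering the LUMO of the O=C–C=C heterodiene so that the catalysed path outruns the thermal background at −40 °C, while one 2,4,6-triisopropylphenyl wall of the catalyst covers the Re face of C1′ so that the strained trans C4=C5 bond of 7 (inner face blocked by its own ring, outer face of the major αα/βα conformers being the one that peracids epoxidise) stacks only on the Si face; concerted but asynchronous suprafacial bond formation (C5–C1′ ahead of O–C4, positive charge building at tertiary C4) fixes the regiochemistry, carries the E geometry into the trans C4-methyl/H-5 relationship and gives C4 R, C5 S and C1′ R with C1 and C9 untouched; the closest known reaction types are chiral phosphoric acid-catalysed hetero-Diels–Alder reactions of ortho-quinone methides with alkenes and the uncatalysed, poorly selective thermal cycloadditions of alkylidene β-triketones with terpenes, neither of which has been shown as a catalyst-controlled reaction of an alkylidene β-triketone with an unactivated trisubstituted cycloalkene.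

## Compound list

1 | 2,4,6-trihydroxyacetophenone | CC(=O)c1c(O)cc(O)cc1O | starting material
2 | acetylsyncarpic acid (2-acetyl-3-hydroxy-4,4,6,6-tetramethylcyclohex-2-ene-1,5-dione) | CC(=O)C1=C(O)C(C)(C)C(=O)C(C)(C)C1=O | intermediate
3 | syncarpic acid (5-hydroxy-2,2,6,6-tetramethylcyclohex-4-ene-1,3-dione) | CC1(C)C(O)=CC(=O)C(C)(C)C1=O | intermediate
4 | isobutyraldehyde | CC(C)C=O | starting material
5 | piperidine Mannich base, racemic (3-hydroxy-4,4,6,6-tetramethyl-2-[2-methyl-1-(piperidin-1-yl)propyl]cyclohex-2-ene-1,5-dione) | CC(C)C(N1CCCCC1)C1=C(O)C(C)(C)C(=O)C(C)(C)C1=O | intermediate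
6 | isobutylidenesyncarpic acid (2,2,4,4-tetramethyl-6-(2-methylpropylidene)cyclohexane-1,3,5-trione) | CC(C)C=C1C(=O)C(C)(C)C(=O)C(C)(C)C1=O | intermediate
7 | (−)-β-caryophyllene | C/C1=C\CCC(=C)[C@H]2CC(C)(C)[C@@H]2CC1 | starting material
8 | myrtucommulone K | C=C1CC[C@H]2[C@@H](C(C)C)C3=C(O[C@]2(C)CC[C@@H]2[C@@H]1CC2(C)C)C(C)(C)C(=O)C(C)(C)C3=O | target

## Step count and risk

Total step count: 4. Longest linear sequence: 4 steps (1 → 2 → 3 → 6 → 8); compounds 4 and 7 are bought.

The three steps most likely to fail:

Step 4 (the proposed new step). Risks: the acid may not outrun the background reaction, may discriminate poorly between the faces of C1′, or may trigger cationic rearrangement of 7 or an ene reaction. The fallback uses known chemistry and replaces catalyst control by the biomimetic domino process with separation. It sets out from 3: syncarpic acid 3, isobutyraldehyde 4 (1.2 equiv) and caryophyllene 7 (2 equiv) are heated with ethylenediammonium diacetate (10 mol%) in toluene at 60 °C, so that 6 forms in the flask (domino Knoevenagel/hetero-Diels–Alder reaction) and is trapped by 7 under substrate control. This is expected to give 8 together with its C1′ epimer 1′-epi-myrtucommulone K F6 and the two adducts of the minor ββ conformer of 7, the (4S,5R,1′R)-diastereomer of myrtucommulone K F7 and the (4S,5R,1′S)-diastereomer of myrtucommulone K F8. Silica gel chromatography followed by preparative HPLC isolates 8, where the fallback comes back to the route.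

Step 3. Risks: bis-adduct formation (Michael addition of a second 3 to 6), tautomerisation of 6 to its dienol, and hydration during work-up. The fallback makes the C–C bond by reductive alkylation and introduces the double bond separately. It sets out from 3: syncarpic acid 3 and isobutyraldehyde 4 are combined with diethyl 2,6-dimethyl-1,4-dihydropyridine-3,5-dicarboxylate and L-proline (20 mol%) in CH2Cl2 at rt to give 2-isobutylsyncarpic acid F3. Selenenylation (PhSeCl, pyridine, CH2Cl2, 0 °C) gives 2-isobutyl-2-(phenylselanyl)syncarpic acid F4. Oxidation (mCPBA, CH2Cl2, −78 °C) gives the selenoxide 2-isobutyl-2-(phenylseleninyl)syncarpic acid F5, which on warming to 0 °C undergoes syn-elimination; the only β-hydrogens are on the side-chain CH2, so the exocyclic alkene forms and the fallback comes back to the route at 6.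

Step 1. Risks: incomplete methylation, O-methylation and over-alkylation mixtures. The fallback installs the two ring methyl groups by a reaction that cannot O-alkylate and leaves only two alkylations for the dearomatising step. It sets out from 1: aminomethylation of 1 (aq. formaldehyde, aq. dimethylamine, EtOH, rt) gives the bis-Mannich base 1-[3,5-bis(dimethylaminomethyl)-2,4,6-trihydroxyphenyl]ethanone F1. Hydrogenolysis (H2 4 bar, 10% Pd/C, AcOH, 60 °C) gives 1-(2,4,6-trihydroxy-3,5-dimethylphenyl)ethanone F2. Geminal methylation at the two methylated ring carbons (MeI 2.5 equiv, NaOMe, MeOH, reflux) then comes back to the route at 2.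

Further compounds
F1 | step 1 | 1-[3,5-bis(dimethylaminomethyl)-2,4,6-trihydroxyphenyl]ethanone | CC(=O)c1c(O)c(CN(C)C)c(O)c(CN(C)C)c1O
F2 | step 1 | 1-(2,4,6-trihydroxy-3,5-dimethylphenyl)ethanone | CC(=O)c1c(O)c(C)c(O)c(C)c1O
F3 | step 3 | 2-isobutylsyncarpic acid (3-hydroxy-4,4,6,6-tetramethyl-2-(2-methylpropyl)cyclohex-2-ene-1,5-dione) | CC(C)CC1=C(O)C(C)(C)C(=O)C(C)(C)C1=O
F4 | step 3 | 2-isobutyl-2-(phenylselanyl)syncarpic acid (2,2,4,4-tetramethyl-6-(2-methylpropyl)-6-(phenylselanyl)cyclohexane-1,3,5-trione) | CC(C)CC1([Se]c2ccccc2)C(=O)C(C)(C)C(=O)C(C)(C)C1=O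
F5 | step 3 | 2-isobutyl-2-(phenylseleninyl)syncarpic acid (2,2,4,4-tetramethyl-6-(2-methylpropyl)-6-(phenylseleninyl)cyclohexane-1,3,5-trione) | CC(C)CC1([Se](=O)c2ccccc2)C(=O)C(C)(C)C(=O)C(C)(C)C1=O
F6 | step 4 | 1′-epi-myrtucommulone K (1R,4R,5S,9S,1′S) | C=C1CC[C@H]2[C@H](C(C)C)C3=C(O[C@]2(C)CC[C@@H]2[C@@H]1CC2(C)C)C(C)(C)C(=O)C(C)(C)C3=O
F7 | step 4 | (4S,5R,1′R)-diastereomer of myrtucommulone K | C=C1CC[C@@H]2[C@@H](C(C)C)C3=C(O[C@@]2(C)CC[C@@H]2[C@@H]1CC2(C)C)C(C)(C)C(=O)C(C)(C)C3=O
F8 | step 4 | (4S,5R,1′S)-diastereomer of myrtucommulone K | C=C1CC[C@@H]2[C@H](C(C)C)C3=C(O[C@@]2(C)CC[C@@H]2[C@@H]1CC2(C)C)C(C)(C)C(=O)C(C)(C)C3=O
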